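**Retrosynthetic overview**

1. Numbering: five-membered ring C1–C2–C3–C4–C5, seven-membered ring C1–C10–C9–C8–C7–C6–C5, C1′ = benzylic carbon. The plan rests on the adjacent pair C4 (quaternary, carrying the methyl group and C1′) and C5 (carrying C6) in the five-membered ring, with C1′ and C6 trans; this maps onto β-alkylation then anti α-alkylation of 2-methylcyclopent-2-enone, whose carbonyl carbon is C3.
2. Late stage: aryl OH ⇐ OMe (thiolate); both CHO ⇐ twofold ortho-lithiation/formylation; C10 carbinol ⇐ hydride opening of the C9–C10 α-epoxide; C3 methylene ⇐ Wolff–Kishner reduction.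
3. Seven-membered ring (the only ring made, closed in step 12) ⇐ ring-closing metathesis to C9=C10 ⇐ copper-catalysed 1,4-addition of isopropenylmagnesium bromide at C1 of the C1=C2 enone ⇐ Saegusa–Ito oxidation of the C3 ketone.
4. Key union: C5–C6 by copper-catalysed asymmetric conjugate addition of Grignard reagent 10 to enone 15, then C4–C1′ by attack of the enolate on the o-quinone methide released from sulfone 14; the five-membered ring and the arene are bought.
5. Fragments: 10 by Evans deconjugative allylation (sets C7); 14 from 2-hydroxy-4,6-dimethoxybenzaldehyde, isobutyllithium and PhSO2Na.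

Key step: step 8

Assumption: the CuBr complex of one enantiomer of 1-[2-(diphenylphosphino)ferrocenyl]ethyldicyclohexylphosphine (Josiphos) is taken to add the alkyl group to the enone face that makes C5 (R) in 16 and 19; that enantiomer is identified in a trial with a simple Grignard reagent and the route is written for it.

**Route**

Step 1
Reactants: 1 auxiliary (S)-4-benzyl-1,3-oxazolidin-2-one; 2 acid chloride 3-methylbut-2-enoyl chloride
Product: 4 imide (S)-4-benzyl-3-(3-methylbut-2-enoyl)-1,3-oxazolidin-2-one, via N-lithio oxazolidinone 3 (not isolated)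
Conditions: n-BuLi, THF, −78 °C; then 2, −78 → 0 °C
Reagents that add atoms: none
Why: N-acylation of the lithiated Evans auxiliary with an acid chloride is the standard way to N-enoyl oxazolidinones and creates no stereocentre.

Step 2
Reactants: 4 imide; 5 allyl iodide
Product: 7 imide (S)-4-benzyl-3-[(2S)-2-(prop-1-en-2-yl)pent-4-enoyl]-1,3-oxazolidin-2-one, via sodium dienolate 6 (not isolated)
Conditions: NaN(SiMe3)2, THF, −78 °C; then 5, −78 → −40 °C
Reagents that add atoms: none
Why: γ-deprotonation gives the sodium-chelated Z-dienolate, which is alkylated at the α-carbon on the face away from the benzyl group (Evans deconjugative alkylation), so the future C7 is set as (2S) in 7.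

Step 3
Reactants: 7 imide
Product: 8 alcohol (2S)-2-(prop-1-en-2-yl)pent-4-en-1-ol
Conditions: LiBH4, MeOH (1 equiv), Et2O, 0 °C
Reagents that add atoms: none
Why: reductive cleavage of the N-acyl oxazolidinone with LiBH4 gives the primary alcohol without touching the α-stereocentre or the alkenes and returns the auxiliary.

Step 4
Reactants: 8 alcohol
Product: 9 bromide (3S)-3-(bromomethyl)-2-methylhexa-1,5-diene
Conditions: CBr4, PPh3, CH2Cl2, 0 °C
Reagents that add atoms: carbon tetrabromide, BrC(Br)(Br)Br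
Why: the Appel bromination converts the primary alcohol at a carbon that is not a stereocentre, so C7 is untouched.

Step 5
Reactants: 9 bromide
Product: 10 Grignard reagent [(2S)-2-(prop-1-en-2-yl)pent-4-en-1-yl]magnesium bromide
Conditions: Mg turnings, Et2O, 25–35 °C; used as a titrated solution
Reagents that add atoms: magnesium, [Mg]
Why: magnesium insertion into the primary C–Br bond gives the Grignard reagent, whose stereocentre is β to magnesium and cannot epimerise.

Step 6
Reactants: 11 aldehyde 2-hydroxy-4,6-dimethoxybenzaldehyde; 12 isobutyllithium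
Product: 13 racemic diol 2-(1-hydroxy-3-methylbutyl)-3,5-dimethoxyphenol
Conditions: 12 (2.2 equiv), THF, −78 → 0 °C; aq NH4Cl
Reagents that add atoms: none
Why: after deprotonation of the phenol the second equivalent of the alkyllithium undergoes 1,2-addition to the aldehyde, and the racemic carbinol is acceptable because C1′ becomes planar in step 8.

Step 7
Reactants: 13 racemic diol
Product: 14 racemic sulfone 3,5-dimethoxy-2-[3-methyl-1-(phenylsulfonyl)butyl]phenol
Conditions: PhSO2Na (1.5 equiv), HCO2H–H2O, 25 °C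
Reagents that add atoms: sodium benzenesulfinate, [Na+].[O-]S(=O)c1ccccc1
Why: acid ionises the electron-rich o-hydroxybenzylic alcohol and the sulfinate adds at sulfur to the resulting quinone methide (known sulfinate capture of o-quinone methides), the position being fixed because the carbon was already attached ortho to the hydroxyl group.

Step 8
Reactants: 10 Grignard reagent; 15 enone 2-methylcyclopent-2-en-1-one; 14 racemic sulfone
Product: 19 ketophenol (2S,3R)-2-[(1S)-1-(2-hydroxy-4,6-dimethoxyphenyl)-3-methylbutyl]-2-methyl-3-[(2R)-2-(prop-1-en-2-yl)pent-4-en-1-yl]cyclopentan-1-one, via bromomagnesium enolate 16 (not isolated), via chloromagnesium phenoxide 17 (not isolated), via o-quinone methide 18 (not isolated)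
Conditions: CuBr·SMe2 (5 mol %), 1-[2-(diphenylphosphino)ferrocenyl]ethyldicyclohexylphosphine (6 mol %, the Josiphos enantiomer that gives 19), t-BuOMe, −78 °C, 10 (1.0 equiv) added slowly to 15 (1.15 equiv); then 14 (1.2 equiv) pre-treated with i-PrMgCl (1.0 equiv per 14, THF, −78 °C) and DMPU, −78 → 0 °C; aq NH4Cl
Reagents that add atoms: none
Why: Proposed new method: the diphosphine–copper catalyst transfers the primary alkyl group of 10 to the β-carbon C5 of 15 (forming C5–C6) and leaves the tetrasubstituted bromomagnesium enolate 16, and on warming the phenoxide 17 expels benzenesulfinate to give the E-configured quinone methide 18, whose exocyclic carbon C1′ is attacked by C4 of 16 (forming C4–C1′) with rearomatisation to a phenoxide that makes the addition irreversible. The closest known reactions are copper-catalysed asymmetric conjugate addition of Grignard reagents to 2-methylcycloalkenones with trapping of the magnesium enolate, and Michael addition of enolates to o-quinone methides released from 2-(1-sulfonylalkyl)phenols; carrying out both in one flask is the untested part. No ring is closed. C5 is set by the ligand on copper, C4 by approach of 18 to the enolate face anti to the new C5 side chain, and C1′ by an open antiperiplanar approach in which the C1′–H lies over the five-membered ring, the quinone-methide ring points away from the C3=C4 bond and the isobutyl group sits beside the enolate oxygen. The step needs C-alkylation over O-alkylation, no organomagnesium reagent left when 18 appears, and an unbridged transition state: O-alkylation would revert through 18 whereas C-alkylation does not, 15 is kept in slight excess over 10 so that no RMgBr remains to add to 18, and DMPU keeps magnesium from bridging the enolate and quinone-methide oxygens, an arrangement that would lead to the C1′ epimer. The C1′ sense is therefore argued from the transition-state model and is not secured by the substrate.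

Step 9
Reactants: 19 ketophenol
Product: 20 ketone (2S,3R)-2-methyl-2-[(1S)-3-methyl-1-(2,4,6-trimethoxyphenyl)butyl]-3-[(2R)-2-(prop-1-en-2-yl)pent-4-en-1-yl]cyclopentan-1-one
Conditions: MeI, K2CO3, DMF, 25 °C
Reagents that add atoms: iodomethane, CI
Why: Williamson methylation of the phenoxide draws the equilibrium between 19 and its cyclic hemiketal to the open ketone and leaves a symmetric 2,4,6-trimethoxyphenyl ring, K2CO3 being too weak to enolise the ketone.

Step 10
Reactants: 20 ketone
Product: 22 enone (4S,5S)-5-methyl-5-[(1S)-3-methyl-1-(2,4,6-trimethoxyphenyl)butyl]-4-[(2R)-2-(prop-1-en-2-yl)pent-4-en-1-yl]cyclopent-2-en-1-one, via silyl enol ether 21 (not isolated)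
Conditions: Me3SiOTf, Et3N, CH2Cl2, 0 °C; then Pd(OAc)2 (1.1 equiv), MeCN, 25 °C
Reagents that add atoms: none
Why: because C4 is quaternary the ketone can enolise only toward C2, so silylation gives one enol ether and Saegusa–Ito oxidation with divalent palladium gives the C1=C2 enone.

Step 11
Reactants: 22 enone; 23 isopropenylmagnesium bromide
Product: 25 ketone (2S,3S,4R)-2-methyl-2-[(1S)-3-methyl-1-(2,4,6-trimethoxyphenyl)butyl]-4-(prop-1-en-2-yl)-3-[(2R)-2-(prop-1-en-2-yl)pent-4-en-1-yl]cyclopentan-1-one, via silyl enol ether 24 (not isolated)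
Conditions: 23 (1.5 equiv), CuBr·SMe2 (10 mol %), Me3SiCl, THF, −78 °C; then 1 M HCl
Reagents that add atoms: none
Why: the copper-catalysed, silyl chloride-accelerated conjugate addition should deliver the isopropenyl group to C1 anti to the adjacent C5 side chain (the usual trans selectivity of 4-substituted cyclopentenones), which sets C1 for the trans ring fusion.

Step 12
Reactants: 25 ketone
Product: 26 bicyclic ketone (1S,3aR,7R,8aS)-1,4-dimethyl-1-[(1S)-3-methyl-1-(2,4,6-trimethoxyphenyl)butyl]-7-(prop-1-en-2-yl)-3,3a,6,7,8,8a-hexahydroazulen-2(1H)-one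
Conditions: second-generation Grubbs catalyst RuCl2(=CHPh)(PCy3)(H2IMes) (5 mol %), CH2Cl2 (0.005 M), 40 °C
Reagents that add atoms: none
Why: ring-closing metathesis starts at the monosubstituted C9 vinyl group and closes the seven-membered ring onto the C10 isopropenyl group (the C7 isopropenyl group could only give a cyclobutene), forming the trisubstituted C9=C10 bond with loss of ethylene.

Step 13
Reactants: 26 bicyclic ketone
Product: 28 alkene (1S,3aR,7R,8aS)-1,4-dimethyl-1-[(1R)-3-methyl-1-(2,4,6-trimethoxyphenyl)butyl]-7-(prop-1-en-2-yl)-1,2,3,3a,6,7,8,8a-octahydroazulene, via hydrazone 27 (not isolated)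
Conditions: N2H4·H2O, KOH, diethylene glycol, 130 °C then 200 °C, under argon
Reagents that add atoms: none
Why: Wolff–Kishner reduction (Huang-Minlon procedure) should remove the C3 carbonyl as it does for cyclopentanones next to a quaternary carbon such as 17-keto steroids, no epimerisable stereocentre lies α to the carbonyl, and isolated alkenes survive when air is excluded.

Step 14
Reactants: 28 alkene
Product: 29 epoxide, the 9α,10α-epoxide of 28 (route numbering, 9R,10S; oxygen syn to H1 and anti to the C7 isopropenyl group)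
Conditions: mCPBA (1.05 equiv), NaHCO3, CH2Cl2, −20 → 0 °C
Reagents that add atoms: mCPBA (3-chloroperbenzoic acid), OOC(=O)c1cccc(Cl)c1
Why: in this Prilezhaev epoxidation the peracid prefers the more electron-rich trisubstituted C9=C10 bond over the 1,1-disubstituted isopropenyl group (as with limonene) and should approach the α face, away from the β-oriented C7 isopropenyl group and H5, a facial preference that is argued and not secured.

Step 15
Reactants: 29 epoxide
Product: 30 alcohol (1S,3aR,4R,7R,8aS)-1,4-dimethyl-1-[(1R)-3-methyl-1-(2,4,6-trimethoxyphenyl)butyl]-7-(prop-1-en-2-yl)decahydroazulen-4-ol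
Conditions: LiAlH4, THF, 65 °C
Reagents that add atoms: none
Why: hydride opens the trisubstituted epoxide by SN2 attack at the less substituted C9, so the oxygen stays on C10 with its α configuration and gives the tertiary carbinol.

Step 16
Reactants: 30 alcohol
Product: 34 dialdehyde 5-{(1R)-1-[(1S,3aR,4R,7R,8aS)-4-hydroxy-1,4-dimethyl-7-(prop-1-en-2-yl)decahydroazulen-1-yl]-3-methylbutyl}-2,4,6-trimethoxybenzene-1,3-dicarbaldehyde, via aryllithium 31 (not isolated), via amino alkoxide 32 (not isolated), via aryllithium 33 (not isolated)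
Conditions: n-BuLi (2.1 equiv), TMEDA, THF, 0 °C; Me2NCH2CH2N(Me)CHO (1.3 equiv), −78 → −20 °C; n-BuLi (2 equiv), −20 → 0 °C; DMF (excess), −78 → 25 °C; aq NH4Cl
Reagents that add atoms: N-[2-(dimethylamino)ethyl]-N-methylformamide, CN(C)CCN(C)C=O; N,N-dimethylformamide, CN(C)C=O
Why: directed ortho-metalation takes place at the two ring positions flanked by methoxy groups, and the α-amino alkoxide formed from the first aryllithium and the formamide protects the first formyl group during the second lithiation (in situ protection), so both aldehydes are introduced without acid and in the presence of the lithium alkoxide of the carbinol.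

Step 17
Reactants: 34 dialdehyde
Product: 35 target 5-{(1R)-1-[(1S,3aR,4R,7R,8aS)-4-hydroxy-1,4-dimethyl-7-(prop-1-en-2-yl)decahydroazulen-1-yl]-3-methylbutyl}-2,4,6-trihydroxybenzene-1,3-dicarbaldehyde
Conditions: NaSEt (10 equiv), DMF, 120 °C; then cold 1 M HCl
Reagents that add atoms: none
Why: thiolate SN2 demethylation is fast for methoxy groups ortho or para to formyl groups and should spare the tertiary alcohol and the isopropenyl group, which Lewis-acidic demethylation would not.

**Compound list**

1 | (S)-4-benzyl-1,3-oxazolidin-2-one | O=C1OC[C@H](Cc2ccccc2)N1 | starting material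
2 | 3-methylbut-2-enoyl chloride | CC(C)=CC(Cl)=O | starting material
3 | N-lithio derivative of 1 | O=C1OC[C@H](Cc2ccccc2)N1[Li] | intermediate
4 | (S)-4-benzyl-3-(3-methylbut-2-enoyl)-1,3-oxazolidin-2-one | CC(C)=CC(=O)N1[C@@H](Cc2ccccc2)COC1=O | intermediate
5 | allyl iodide (3-iodoprop-1-ene) | C=CCI | starting material
6 | sodium Z-dienolate of 4 | C=C(C)/C=C(\O[Na])N1[C@@H](Cc2ccccc2)COC1=O | intermediate
7 | (S)-4-benzyl-3-[(2S)-2-(prop-1-en-2-yl)pent-4-enoyl]-1,3-oxazolidin-2-one | C=CC[C@@H](C(C)=C)C(=O)N1[C@@H](Cc2ccccc2)COC1=O | intermediate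
8 | (2S)-2-(prop-1-en-2-yl)pent-4-en-1-ol | C=CC[C@@H](C(C)=C)CO | intermediate
9 | (3S)-3-(bromomethyl)-2-methylhexa-1,5-diene | C=CC[C@@H](C(C)=C)CBr | intermediate
10 | [(2S)-2-(prop-1-en-2-yl)pent-4-en-1-yl]magnesium bromide | C=CC[C@@H](C(C)=C)C[Mg]Br | intermediate
11 | 2-hydroxy-4,6-dimethoxybenzaldehyde | COc1cc(O)c(C=O)c(OC)c1 | starting material
12 | isobutyllithium | CC(C)C[Li] | starting material
13 | 2-(1-hydroxy-3-methylbutyl)-3,5-dimethoxyphenol (racemic) | CC(C)CC(O)c1c(O)cc(OC)cc1OC | intermediate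
14 | 3,5-dimethoxy-2-[3-methyl-1-(phenylsulfonyl)butyl]phenol (racemic) | CC(C)CC(c1c(O)cc(OC)cc1OC)S(=O)(=O)c2ccccc2 | intermediate
15 | 2-methylcyclopent-2-en-1-one | CC1=CCCC1=O | starting material
16 | bromomagnesium (3R)-2-methyl-3-[(2R)-2-(prop-1-en-2-yl)pent-4-en-1-yl]cyclopent-1-en-1-olate | C=CC[C@@H](C(C)=C)C[C@H]1CCC(O[Mg]Br)=C1C | intermediate
17 | chloromagnesium phenoxide of 14 | CC(C)CC(c1c(O[Mg]Cl)cc(OC)cc1OC)S(=O)(=O)c2ccccc2 | intermediate
18 | (E)-3,5-dimethoxy-6-(3-methylbutylidene)cyclohexa-2,4-dien-1-one | CC(C)C/C=C1/C(=O)C=C(OC)C=C1OC | intermediate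
19 | (2S,3R)-2-[(1S)-1-(2-hydroxy-4,6-dimethoxyphenyl)-3-methylbutyl]-2-methyl-3-[(2R)-2-(prop-1-en-2-yl)pent-4-en-1-yl]cyclopentan-1-one | C=CC[C@@H](C(C)=C)C[C@H]1CCC(=O)[C@]1(C)[C@@H](CC(C)C)c2c(O)cc(OC)cc2OC | intermediate
20 | (2S,3R)-2-methyl-2-[(1S)-3-methyl-1-(2,4,6-trimethoxyphenyl)butyl]-3-[(2R)-2-(prop-1-en-2-yl)pent-4-en-1-yl]cyclopentan-1-one | C=CC[C@@H](C(C)=C)C[C@H]1CCC(=O)[C@]1(C)[C@@H](CC(C)C)c2c(OC)cc(OC)cc2OC | intermediate
21 | trimethylsilyl enol ether of 20 (C2=C3) | C=CC[C@@H](C(C)=C)C[C@H]1CC=C(O[Si](C)(C)C)[C@]1(C)[C@@H](CC(C)C)c2c(OC)cc(OC)cc2OC | intermediate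
22 | (4S,5S)-5-methyl-5-[(1S)-3-methyl-1-(2,4,6-trimethoxyphenyl)butyl]-4-[(2R)-2-(prop-1-en-2-yl)pent-4-en-1-yl]cyclopent-2-en-1-one | C=CC[C@@H](C(C)=C)C[C@H]1C=CC(=O)[C@]1(C)[C@@H](CC(C)C)c2c(OC)cc(OC)cc2OC | intermediate
23 | isopropenylmagnesium bromide | C=C(C)[Mg]Br | starting material
24 | trimethylsilyl enol ether of 25 (C2=C3) | C=C(C)[C@@H]1C=C(O[Si](C)(C)C)[C@](C)([C@@H](CC(C)C)c2c(OC)cc(OC)cc2OC)[C@H]1C[C@@H](CC=C)C(C)=C | intermediate
25 | (2S,3S,4R)-2-methyl-2-[(1S)-3-methyl-1-(2,4,6-trimethoxyphenyl)butyl]-4-(prop-1-en-2-yl)-3-[(2R)-2-(prop-1-en-2-yl)pent-4-en-1-yl]cyclopentan-1-one | C=C(C)[C@@H]1CC(=O)[C@](C)([C@@H](CC(C)C)c2c(OC)cc(OC)cc2OC)[C@H]1C[C@@H](CC=C)C(C)=C | intermediate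
26 | (1S,3aR,7R,8aS)-1,4-dimethyl-1-[(1S)-3-methyl-1-(2,4,6-trimethoxyphenyl)butyl]-7-(prop-1-en-2-yl)-3,3a,6,7,8,8a-hexahydroazulen-2(1H)-one | C=C(C)[C@@H]1CC=C(C)[C@@H]2CC(=O)[C@](C)([C@@H](CC(C)C)c3c(OC)cc(OC)cc3OC)[C@H]2C1 | intermediate
27 | hydrazone of 26 | C=C(C)[C@@H]1CC=C(C)[C@@H]2CC(=NN)[C@](C)([C@@H](CC(C)C)c3c(OC)cc(OC)cc3OC)[C@H]2C1 | intermediate
28 | (1S,3aR,7R,8aS)-1,4-dimethyl-1-[(1R)-3-methyl-1-(2,4,6-trimethoxyphenyl)butyl]-7-(prop-1-en-2-yl)-1,2,3,3a,6,7,8,8a-octahydroazulene | C=C(C)[C@@H]1CC=C(C)[C@@H]2CC[C@](C)([C@@H](CC(C)C)c3c(OC)cc(OC)cc3OC)[C@H]2C1 | intermediate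
29 | 9α,10α-epoxide of 28 (route numbering, 9R,10S) | C=C(C)[C@@H]1C[C@H]3O[C@@]3(C)[C@@H]2CC[C@](C)([C@@H](CC(C)C)c4c(OC)cc(OC)cc4OC)[C@H]2C1 | intermediate
30 | (1S,3aR,4R,7R,8aS)-1,4-dimethyl-1-[(1R)-3-methyl-1-(2,4,6-trimethoxyphenyl)butyl]-7-(prop-1-en-2-yl)decahydroazulen-4-ol | C=C(C)[C@@H]1CC[C@@](C)(O)[C@@H]2CC[C@](C)([C@@H](CC(C)C)c3c(OC)cc(OC)cc3OC)[C@H]2C1 | intermediate
31 | lithium alkoxide of 30 lithiated at one free ring position | C=C(C)[C@@H]1CC[C@@](C)(O[Li])[C@@H]2CC[C@](C)([C@@H](CC(C)C)c3c(OC)c([Li])c(OC)cc3OC)[C@H]2C1 | intermediate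
32 | lithium α-amino alkoxide adduct of 31 with the formamide | C=C(C)[C@@H]1CC[C@@](C)(O[Li])[C@@H]2CC[C@](C)([C@@H](CC(C)C)c3c(OC)c(C(O[Li])N(C)CCN(C)C)c(OC)cc3OC)[C@H]2C1 | intermediate
33 | 32 lithiated at the remaining ring position | C=C(C)[C@@H]1CC[C@@](C)(O[Li])[C@@H]2CC[C@](C)([C@@H](CC(C)C)c3c(OC)c(C(O[Li])N(C)CCN(C)C)c(OC)c([Li])c3OC)[C@H]2C1 | intermediate
34 | 5-{(1R)-1-[(1S,3aR,4R,7R,8aS)-4-hydroxy-1,4-dimethyl-7-(prop-1-en-2-yl)decahydroazulen-1-yl]-3-methylbutyl}-2,4,6-trimethoxybenzene-1,3-dicarbaldehyde | C=C(C)[C@@H]1CC[C@@](C)(O)[C@@H]2CC[C@](C)([C@@H](CC(C)C)c3c(OC)c(C=O)c(OC)c(C=O)c3OC)[C@H]2C1 | intermediate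
35 | 5-{(1R)-1-[(1S,3aR,4R,7R,8aS)-4-hydroxy-1,4-dimethyl-7-(prop-1-en-2-yl)decahydroazulen-1-yl]-3-methylbutyl}-2,4,6-trihydroxybenzene-1,3-dicarbaldehyde | C=C(C)[C@@H]1CC[C@@](C)(O)[C@@H]2CC[C@](C)([C@@H](CC(C)C)c3c(O)c(C=O)c(O)c(C=O)c3O)[C@H]2C1 | target

**Step count and risks**

Total steps: 17. Longest linear sequence: 15 steps (steps 1–5, then 8–17).

Steps most likely to fail:

1. Step 8 (Proposed new method). What may go wrong: the quinone methide may be consumed by self-condensation before the hindered tetrasubstituted enolate attacks it, and if magnesium bridges the enolate and quinone-methide oxygens the addition would run through the closed arrangement and give the C1′ epimer.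
Fallback, known steps, setting out from 10 and 15 and returning at 20 (19 and step 9 are bypassed): the same copper-catalysed conjugate addition is quenched with Me3SiCl and Et3N to give the trimethylsilyl enol ether F1. Separately, 3-methyl-1-(2,4,6-trimethoxyphenyl)butan-1-one F2 (from 1,3,5-trimethoxybenzene, 3-methylbutanoic acid and (CF3CO)2O) is reduced with BH3·SMe2 and (R)-2-methyl-CBS-oxazaborolidine to (1S)-3-methyl-1-(2,4,6-trimethoxyphenyl)butan-1-ol F3. F3 is complexed with Cr(CO)6 (Bu2O–THF, reflux) to the Cr(CO)3 complex F4 and acetylated (Ac2O, pyridine) to the acetate complex F5. BF3·OEt2 (CH2Cl2, −78 °C) ionises F5 in the presence of F1 to give the Cr(CO)3 complex of the coupled ketone F6. Cr(CO)3-stabilised benzylic cations are substituted by silyl enol ethers with retention, since the leaving group departs and the nucleophile enters anti to chromium; C1′ is thus dictated by the (S) configuration of F5, while C4 is again set anti to the C5 chain. Exposure of F6 to air and light in Et2O removes the metal and gives 20.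

2. Step 14. What may go wrong: poor facial selectivity, since attack of the peracid on the β face would give the C10 epimer after hydride opening, and competing epoxidation of the isopropenyl group would waste material.
Fallback, setting out from 28 and returning at 29: if the β-epoxide F7 is the main product, it is hydrolysed (HClO4 cat., THF–H2O, 0 °C) with inversion at the tertiary C10 to the 9β,10α-diol F8. The secondary hydroxyl is mesylated selectively (MeSO2Cl, Et3N, CH2Cl2, 0 °C) to the 9β-mesylate F9. K2CO3 in MeOH then closes the ring by attack of the C10 alkoxide on C9 with inversion; this classical epoxide inversion gives the α-epoxide 29.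

3. Step 13. What may go wrong: hydrazone formation at the carbonyl flanked by the quaternary C4 may stall, and the forcing alkaline conditions may then cleave aryl methyl ethers or shift the C9=C10 bond.
Fallback, setting out from 26 and returning at 28: NaBH4 (MeOH, 0 °C) reduces the ketone to the C3 alcohol F10 (β-hydroxyl expected from hydride approach on the methyl-bearing face; either epimer serves). NaH, CS2 and MeI (THF) give the S-methyl xanthate F11, and Bu3SnH with AIBN (toluene, 90 °C) removes the oxygen (Barton–McCombie deoxygenation) to give 28.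

**Further compounds**

F1 | step 8 | trimethyl({(3R)-2-methyl-3-[(2R)-2-(prop-1-en-2-yl)pent-4-en-1-yl]cyclopent-1-en-1-yl}oxy)silane | C=CC[C@@H](C(C)=C)C[C@H]1CCC(O[Si](C)(C)C)=C1C
F2 | step 8 | 3-methyl-1-(2,4,6-trimethoxyphenyl)butan-1-one | CC(C)CC(=O)c1c(OC)cc(OC)cc1OC
F3 | step 8 | (1S)-3-methyl-1-(2,4,6-trimethoxyphenyl)butan-1-ol | CC(C)C[C@H](O)c1c(OC)cc(OC)cc1OC
F4 | step 8 | Cr(CO)3 complex of F3 | CC(C)C[C@H](O)c1c(OC)cc(OC)cc1OC.[Cr].[C-]#[O+].[C-]#[O+].[C-]#[O+]
F5 | step 8 | Cr(CO)3 complex of the acetate of F3 | CC(C)C[C@H](OC(C)=O)c1c(OC)cc(OC)cc1OC.[Cr].[C-]#[O+].[C-]#[O+].[C-]#[O+]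
F6 | step 8 | Cr(CO)3 complex of 20 | C=CC[C@@H](C(C)=C)C[C@H]1CCC(=O)[C@]1(C)[C@@H](CC(C)C)c2c(OC)cc(OC)cc2OC.[Cr].[C-]#[O+].[C-]#[O+].[C-]#[O+]
F7 | step 14 | 9β,10β-epoxide of 28 (C9,C10 diastereomer of 29) | C=C(C)[C@@H]1C[C@@H]3O[C@]3(C)[C@@H]2CC[C@](C)([C@@H](CC(C)C)c4c(OC)cc(OC)cc4OC)[C@H]2C1
F8 | step 14 | 9β,10α-diol from F7 | C=C(C)[C@@H]1C[C@H](O)[C@@](C)(O)[C@@H]2CC[C@](C)([C@@H](CC(C)C)c3c(OC)cc(OC)cc3OC)[C@H]2C1
F9 | step 14 | 9β-methanesulfonate of F8 | C=C(C)[C@@H]1C[C@H](OS(C)(=O)=O)[C@@](C)(O)[C@@H]2CC[C@](C)([C@@H](CC(C)C)c3c(OC)cc(OC)cc3OC)[C@H]2C1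
F10 | step 13 | C3 β-alcohol from 26 | C=C(C)[C@@H]1CC=C(C)[C@@H]2C[C@H](O)[C@](C)([C@@H](CC(C)C)c3c(OC)cc(OC)cc3OC)[C@H]2C1
F11 | step 13 | S-methyl xanthate of F10 | C=C(C)[C@@H]1CC=C(C)[C@@H]2C[C@H](OC(=S)SC)[C@](C)([C@@H](CC(C)C)c3c(OC)cc(OC)cc3OC)[C@H]2C1
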